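**Plan**
- Late C7 hydroxylation and C8 methylenation lead back to a trans-decalin 8-ketone. Ring A is then cut at C2–C3 and C4–C5, which releases methyl methacrylate (C3, C4, C18, C19) and a ring-B keto acid.
- Enabling feature: the acyl carbon C2 and the ring-B ketone carbon C5 are 1,4-related through C1 and the quaternary C10. An acyl radical at C2 and the C5 carbonyl can therefore clasp the two alkene carbons of methacrylate into the six-membered ring A (C1–C2–C3–C4–C5–C10).
- Forward: ring B first (quinone monoketal, enone, conjugate addition/enolate alkylation), then ring A by a radical–polar crossover annulation, then removal of the C5 oxygen to give the trans-decalin, then C2, C19, C8 and C7 adjustments.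
- Stereochemistry: C9 from a copper/chiral carbene conjugate addition; C10 by anti alkylation; C4 in the key step; C5 by hydrogen-atom-transfer hydrogenation; C2 by dissolving-metal reduction; C7 by SeO2 ene/[2,3] oxidation from the α face.
- Helpers: dimethyl ketal (C8), dioxolane (C13), silyl ether (O2), the lost carboxylate of the keto acid and the C5 hydroxyl.

Key step: step 5

Remark: all carbons carry their labdane numbers from the first ring-B intermediate onward (ring A: C1–C5 and C10; ring B: C5–C10; side chain C11–C13 and C16 on C9; C17 on C8; C18 α and C19 β on C4; C20 on C10), and α means the face opposite C20.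

Step 1
Reactants: 1 4-methoxy-2-methylphenol
Product: 2 4,4-dimethoxy-2-methylcyclohexa-2,5-dien-1-one
Conditions: PhI(OAc)2, MeOH, 0 °C
Reagents that add atoms: methanol (CO)
Why: Hypervalent-iodine oxidative dearomatisation of a para-methoxyphenol in methanol is the standard route to quinone monoketals and creates no stereocentre.

Step 2
Reactants: 2 4,4-dimethoxy-2-methylcyclohexa-2,5-dien-1-one
Product: 3 4,4-dimethoxy-2-methylcyclohex-2-en-1-one
Conditions: RhCl(PPh3)3 (cat.), H2 (1 atm), benzene, rt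
Reagents that add atoms: none
Why: Homogeneous rhodium-catalysed hydrogenation discriminates the unhindered disubstituted enone alkene from the trisubstituted 2-methyl enone alkene and does not hydrogenolyse the allylic ketal, so only the C6=C7 bond is saturated and no stereocentre arises.

Step 3
Reactants: 3 4,4-dimethoxy-2-methylcyclohex-2-en-1-one; 4 2-(2-bromoethyl)-2-methyl-1,3-dioxolane; 5 ethyl 2-(bromomethyl)prop-2-enoate
Product: 8 ethyl 2-{[(1R,2R)-3,3-dimethoxy-1-methyl-2-[2-(2-methyl-1,3-dioxolan-2-yl)ethyl]-6-oxocyclohexyl]methyl}prop-2-enoate, via Grignard reagent 6 (not isolated), via bromomagnesium enolate 7 (not isolated)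
Conditions: 4, Mg, THF; then 3, Cu(OTf)2 (5 mol%), C2-symmetric chiral imidazolinium chloride (carbene precursor, 6 mol%, enantiomer that gives R at C9), Et2O, −30 °C; then 5, DMPU, −30 °C to rt
Reagents that add atoms: none
Why: Copper-catalysed asymmetric conjugate addition of a Grignard reagent to a 2-methylcyclohexenone followed by alkylation of the magnesium enolate is an established route to vicinal tertiary and quaternary centres: the chiral carbene–copper catalyst fixes C9 as R, and the allylic bromide (SN2′) enters the enolate face anti to the new C9 chain, which leaves the C10 methyl cis to that chain.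

Step 4
Reactants: 8 ethyl 2-{[(1R,2R)-3,3-dimethoxy-1-methyl-2-[2-(2-methyl-1,3-dioxolan-2-yl)ethyl]-6-oxocyclohexyl]methyl}prop-2-enoate
Product: 10 lithium 3-[(1R,2R)-3,3-dimethoxy-1-methyl-2-[2-(2-methyl-1,3-dioxolan-2-yl)ethyl]-6-oxocyclohexyl]-2-oxopropanoate, via α-keto ester 9 (not isolated)
Conditions: O3, CH2Cl2, −78 °C; Me2S; then LiOH (1.0 equiv), THF/H2O, 0 °C; freeze-dry
Reagents that add atoms: ozone (O=[O+][O-]); lithium hydroxide ([Li+].[OH-])
Why: Ozonolysis cleaves the only alkene (the 1,1-disubstituted acrylate) to the α-keto ester, whose activated ester is saponified by one equivalent of LiOH in the cold before the hindered ring ketone can enolise, and no stereocentre is touched.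

Step 5
Reactants: 10 lithium 3-[(1R,2R)-3,3-dimethoxy-1-methyl-2-[2-(2-methyl-1,3-dioxolan-2-yl)ethyl]-6-oxocyclohexyl]-2-oxopropanoate; 11 methyl 2-methylprop-2-enoate (methyl methacrylate)
Product: 13 methyl 13,13-ethylenedioxy-5β-hydroxy-8,8-dimethoxy-2-oxo-14,15,17-trinorlabdan-19-oate, via lithium ester enolate 12 (not isolated)
Conditions: [Ir(dF(CF3)ppy)2(dtbbpy)]PF6 (1 mol%), 11 (3 equiv), dry DMA, 4 Å MS, 450 nm LEDs, rt; then AcOH (1 equiv)
Reagents that add atoms: none
Why: Proposed new method: the excited trivalent iridium photocatalyst oxidises carboxylate 10, loss of CO2 gives the C2 acyl radical, which adds to the CH2 terminus of 11 (C2–C3 bond), and the tertiary α-ester radical is reduced by the divalent iridium complex to lithium enolate 12, which in the proton-free medium adds to the C5 ketone (C4–C5 bond) instead of being protonated. The closest known reaction types are the photoredox decarboxylative Giese addition of α-oxo acids to acrylates and the radical–polar crossover Giese/aldol annulations started by metal-hydride hydrogen-atom transfer, in which the enolate is likewise trapped by a tethered ketone. Ring A closes by a 6-(enolexo)-exo-trig aldol through a lithium-chelated chair in which the C10 methyl is axial on the forming ring. The new quaternary centre C4 is set by that chair: the flat enolate carbon rather than the C4 methyl takes the pseudo-axial site syn to the axial C10 methyl (a methyl/methyl 1,3-diaxial clash is avoided), which puts the ester β (cis to C20) and the methyl α; the C5 carbinol is expected β (cis-type closure) but is erased in step 6, and C2 stays trigonal. Chemoselectivity is secured by the excess of 11 (acyl radical trapped before decarbonylation), by the absence of any proton source before the quench, and by the tether length, which leaves C5 as the only carbonyl within reach of a six-membered transition state.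

Step 6
Reactants: 13 methyl 13,13-ethylenedioxy-5β-hydroxy-8,8-dimethoxy-2-oxo-14,15,17-trinorlabdan-19-oate
Product: 14 methyl 13,13-ethylenedioxy-8,8-dimethoxy-2-oxo-14,15,17-trinorlabd-5-en-19-oate
Conditions: SOCl2, pyridine, CH2Cl2, 0 °C
Reagents that add atoms: none
Why: Dehydration of the tertiary alcohol through its chlorosulfite (SOCl2/pyridine elimination) can only place the alkene between C5 and C6 because C4 and C10 carry no hydrogen, so the C5 carbinol centre (whichever epimer step 5 gave) is erased without touching C4 or C10.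

Step 7
Reactants: 14 methyl 13,13-ethylenedioxy-8,8-dimethoxy-2-oxo-14,15,17-trinorlabd-5-en-19-oate
Product: 15 methyl 13,13-ethylenedioxy-8,8-dimethoxy-2-oxo-14,15,17-trinorlabdan-19-oate (5α-H, trans-decalin)
Conditions: Mn(dpm)3 (10 mol%), PhSiH3, tert-butyl hydroperoxide, 2-propanol, rt
Reagents that add atoms: none
Why: Hydrogen-atom-transfer hydrogenation with a manganese hydride adds H to C6 and then to the tertiary C5 radical from the α face, opposite the axial C10 methyl and C4 ester, which is also the route to the thermodynamically preferred trans-decalin (5α-H).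

Step 8
Reactants: 15 methyl 13,13-ethylenedioxy-8,8-dimethoxy-2-oxo-14,15,17-trinorlabdan-19-oate
Product: 16 methyl 13,13-ethylenedioxy-2α-hydroxy-8,8-dimethoxy-14,15,17-trinorlabdan-19-oate
Conditions: Li, NH3(l)/THF, tert-butanol (2 equiv), −78 °C, short time; NH4Cl
Reagents that add atoms: none
Why: Dissolving-metal reduction of a cyclohexanone gives the thermodynamically favoured equatorial alcohol, here 2α-OH (a hydride would come from the open α face and give the axial 2β epimer), while the hindered neopentyl ester and both ketals survive the short reaction at −78 °C.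

Step 9
Reactants: 16 methyl 13,13-ethylenedioxy-2α-hydroxy-8,8-dimethoxy-14,15,17-trinorlabdan-19-oate
Product: 17 methyl 2α-(tert-butyldimethylsilyloxy)-13,13-ethylenedioxy-8,8-dimethoxy-14,15,17-trinorlabdan-19-oate
Conditions: tert-butyldimethylsilyl chloride, imidazole, DMF, rt
Reagents that add atoms: tert-butyldimethylsilyl chloride (CC(C)(C)[Si](C)(C)Cl)
Why: Standard silylation of an unhindered equatorial secondary alcohol; no stereocentre is touched.

Step 10
Reactants: 17 methyl 2α-(tert-butyldimethylsilyloxy)-13,13-ethylenedioxy-8,8-dimethoxy-14,15,17-trinorlabdan-19-oate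
Product: 18 methyl 2α-(tert-butyldimethylsilyloxy)-13,13-ethylenedioxy-8-oxo-14,15,17-trinorlabdan-19-oate
Conditions: pyridinium p-toluenesulfonate (cat.), acetone/H2O, rt
Reagents that add atoms: water (O)
Why: An acyclic dimethyl ketal is hydrolysed much faster than a 1,3-dioxolane, so mild acid in wet acetone frees only the C8 ketone, and C9 keeps its equatorial β chain, which is also the thermodynamic arrangement next to the ketone.

Step 11
Reactants: 18 methyl 2α-(tert-butyldimethylsilyloxy)-13,13-ethylenedioxy-8-oxo-14,15,17-trinorlabdan-19-oate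
Product: 19 methyl 2α-(tert-butyldimethylsilyloxy)-13,13-ethylenedioxy-14,15-dinorlabd-8(17)-en-19-oate
Conditions: Ph3PCH3Br, KN(SiMe3)2, THF, 0 °C; then 18, rt to 50 °C
Reagents that add atoms: methyltriphenylphosphonium bromide (C[P+](c1ccccc1)(c1ccccc1)c1ccccc1.[Br-])
Why: Wittig methylenation of 8-oxo decalins of this type is routine, the hindered axial methyl ester and the silyl ether are inert to the ylide, and C9 cannot end up in anything but its more stable equatorial configuration.

Step 12
Reactants: 19 methyl 2α-(tert-butyldimethylsilyloxy)-13,13-ethylenedioxy-14,15-dinorlabd-8(17)-en-19-oate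
Product: 20 2α-(tert-butyldimethylsilyloxy)-13,13-ethylenedioxy-14,15-dinorlabd-8(17)-en-19-ol
Conditions: LiAlH4, THF, 0 °C to reflux
Reagents that add atoms: none
Why: LiAlH4 reduces even the hindered axial ester to the primary alcohol and leaves alkene, silyl ether and dioxolane untouched.

Step 13
Reactants: 20 2α-(tert-butyldimethylsilyloxy)-13,13-ethylenedioxy-14,15-dinorlabd-8(17)-en-19-ol
Product: 21 19-acetoxy-2α-(tert-butyldimethylsilyloxy)-13,13-ethylenedioxy-14,15-dinorlabd-8(17)-ene
Conditions: Ac2O, pyridine, DMAP (cat.), CH2Cl2, rt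
Reagents that add atoms: acetic anhydride (CC(=O)OC(C)=O)
Why: Standard acetylation of the only free hydroxyl group.

Step 14
Reactants: 21 19-acetoxy-2α-(tert-butyldimethylsilyloxy)-13,13-ethylenedioxy-14,15-dinorlabd-8(17)-ene
Product: 22 19-acetoxy-2α-(tert-butyldimethylsilyloxy)-13,13-ethylenedioxy-14,15-dinorlabd-8(17)-en-7α-ol
Conditions: SeO2 (cat.), tert-butyl hydroperoxide, CH2Cl2, rt
Reagents that add atoms: selenium dioxide (O=[Se]=O), the oxygen donor, turned over by tert-butyl hydroperoxide (CC(C)(C)OO)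
Why: SeO2-catalysed allylic hydroxylation (ene reaction followed by [2,3]-sigmatropic rearrangement) of a labd-8(17)-ene attacks the exocyclic alkene from the α face opposite the axial C10 methyl, prefers the C7 methylene over the tertiary C9–H, and returns the double bond to C8=C17 with the new hydroxyl axial (7α).

Step 15
Reactants: 22 19-acetoxy-2α-(tert-butyldimethylsilyloxy)-13,13-ethylenedioxy-14,15-dinorlabd-8(17)-en-7α-ol
Product: 23 [(1S,3R,4aS,5R,7R,8aR)-3,7-dihydroxy-1,4a-dimethyl-6-methylidene-5-(3-oxobutyl)decahydronaphthalen-1-yl]methyl acetate (19-acetoxy-2α,7α-dihydroxy-14,15-dinorlabd-8(17)-en-13-one)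
Conditions: HF (48% aq.), MeCN, 0 °C to rt
Reagents that add atoms: water (O)
Why: Aqueous HF cleaves the secondary silyl ether and hydrolyses the dioxolane in one operation, conditions under which the acetate, the allylic alcohol and the exocyclic alkene are stable, and no stereocentre is touched.

**Compound list**
1 | 4-methoxy-2-methylphenol | COc1ccc(O)c(C)c1 | starting material
2 | 4,4-dimethoxy-2-methylcyclohexa-2,5-dien-1-one | COC1(OC)C=CC(=O)C(C)=C1 | intermediate
3 | 4,4-dimethoxy-2-methylcyclohex-2-en-1-one | COC1(OC)CCC(=O)C(C)=C1 | intermediate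
4 | 2-(2-bromoethyl)-2-methyl-1,3-dioxolane | CC1(CCBr)OCCO1 | starting material
5 | ethyl 2-(bromomethyl)prop-2-enoate | C=C(CBr)C(=O)OCC | starting material
6 | [2-(2-methyl-1,3-dioxolan-2-yl)ethyl]magnesium bromide | CC1(CC[Mg]Br)OCCO1 | intermediate (not isolated)
7 | bromomagnesium enolate of (3R)-4,4-dimethoxy-2-methyl-3-[2-(2-methyl-1,3-dioxolan-2-yl)ethyl]cyclohexan-1-one | COC1(OC)CCC(O[Mg]Br)=C(C)[C@H]1CCC1(C)OCCO1 | intermediate (not isolated)
8 | ethyl 2-{[(1R,2R)-3,3-dimethoxy-1-methyl-2-[2-(2-methyl-1,3-dioxolan-2-yl)ethyl]-6-oxocyclohexyl]methyl}prop-2-enoate | COC1(OC)CCC(=O)[C@](C)(CC(=C)C(=O)OCC)[C@H]1CCC1(C)OCCO1 | intermediate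
9 | ethyl 3-[(1R,2R)-3,3-dimethoxy-1-methyl-2-[2-(2-methyl-1,3-dioxolan-2-yl)ethyl]-6-oxocyclohexyl]-2-oxopropanoate | COC1(OC)CCC(=O)[C@](C)(CC(=O)C(=O)OCC)[C@H]1CCC1(C)OCCO1 | intermediate (not isolated)
10 | lithium 3-[(1R,2R)-3,3-dimethoxy-1-methyl-2-[2-(2-methyl-1,3-dioxolan-2-yl)ethyl]-6-oxocyclohexyl]-2-oxopropanoate | COC1(OC)CCC(=O)[C@](C)(CC(=O)C(=O)[O-])[C@H]1CCC1(C)OCCO1.[Li+] | intermediate
11 | methyl 2-methylprop-2-enoate (methyl methacrylate) | C=C(C)C(=O)OC | starting material
12 | lithium enolate of methyl 5-[(1R,2R)-3,3-dimethoxy-1-methyl-2-[2-(2-methyl-1,3-dioxolan-2-yl)ethyl]-6-oxocyclohexyl]-2-methyl-4-oxopentanoate | COC1(OC)CCC(=O)[C@](C)(CC(=O)CC(C)=C(OC)O[Li])[C@H]1CCC1(C)OCCO1 | intermediate (not isolated)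
13 | methyl 13,13-ethylenedioxy-5β-hydroxy-8,8-dimethoxy-2-oxo-14,15,17-trinorlabdan-19-oate (4α-methyl, 4β-ester, 9β-chain, 10β-methyl) | COC1(OC)CC[C@]2(O)[C@@](C)(C(=O)OC)CC(=O)C[C@]2(C)[C@H]1CCC1(C)OCCO1 | intermediate
14 | methyl 13,13-ethylenedioxy-8,8-dimethoxy-2-oxo-14,15,17-trinorlabd-5-en-19-oate | COC1(OC)CC=C2[C@@](C)(C(=O)OC)CC(=O)C[C@]2(C)[C@H]1CCC1(C)OCCO1 | intermediate
15 | methyl 13,13-ethylenedioxy-8,8-dimethoxy-2-oxo-14,15,17-trinorlabdan-19-oate (5α-H) | COC1(OC)CC[C@H]2[C@@](C)(C(=O)OC)CC(=O)C[C@]2(C)[C@H]1CCC1(C)OCCO1 | intermediate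
16 | methyl 13,13-ethylenedioxy-2α-hydroxy-8,8-dimethoxy-14,15,17-trinorlabdan-19-oate | COC1(OC)CC[C@H]2[C@@](C)(C(=O)OC)C[C@H](O)C[C@]2(C)[C@H]1CCC1(C)OCCO1 | intermediate
17 | methyl 2α-(tert-butyldimethylsilyloxy)-13,13-ethylenedioxy-8,8-dimethoxy-14,15,17-trinorlabdan-19-oate | COC1(OC)CC[C@H]2[C@@](C)(C(=O)OC)C[C@H](O[Si](C)(C)C(C)(C)C)C[C@]2(C)[C@H]1CCC1(C)OCCO1 | intermediate
18 | methyl 2α-(tert-butyldimethylsilyloxy)-13,13-ethylenedioxy-8-oxo-14,15,17-trinorlabdan-19-oate | O=C1CC[C@H]2[C@@](C)(C(=O)OC)C[C@H](O[Si](C)(C)C(C)(C)C)C[C@]2(C)[C@H]1CCC1(C)OCCO1 | intermediate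
19 | methyl 2α-(tert-butyldimethylsilyloxy)-13,13-ethylenedioxy-14,15-dinorlabd-8(17)-en-19-oate | C=C1CC[C@H]2[C@@](C)(C(=O)OC)C[C@H](O[Si](C)(C)C(C)(C)C)C[C@]2(C)[C@H]1CCC1(C)OCCO1 | intermediate
20 | 2α-(tert-butyldimethylsilyloxy)-13,13-ethylenedioxy-14,15-dinorlabd-8(17)-en-19-ol | C=C1CC[C@H]2[C@@](C)(CO)C[C@H](O[Si](C)(C)C(C)(C)C)C[C@]2(C)[C@H]1CCC1(C)OCCO1 | intermediate
21 | 19-acetoxy-2α-(tert-butyldimethylsilyloxy)-13,13-ethylenedioxy-14,15-dinorlabd-8(17)-ene | C=C1CC[C@H]2[C@@](C)(COC(C)=O)C[C@H](O[Si](C)(C)C(C)(C)C)C[C@]2(C)[C@H]1CCC1(C)OCCO1 | intermediate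
22 | 19-acetoxy-2α-(tert-butyldimethylsilyloxy)-13,13-ethylenedioxy-14,15-dinorlabd-8(17)-en-7α-ol | C=C1[C@H](O)C[C@H]2[C@@](C)(COC(C)=O)C[C@H](O[Si](C)(C)C(C)(C)C)C[C@]2(C)[C@H]1CCC1(C)OCCO1 | intermediate
23 | [(1S,3R,4aS,5R,7R,8aR)-3,7-dihydroxy-1,4a-dimethyl-6-methylidene-5-(3-oxobutyl)decahydronaphthalen-1-yl]methyl acetate | C=C1[C@H](O)C[C@H]2[C@@](C)(COC(C)=O)C[C@H](O)C[C@]2(C)[C@H]1CCC(C)=O | target

**Totals**
Total step count: 15. Longest linear sequence: 15 steps (1 to 23); compounds 4, 5 and 11 are bought.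

**Steps most likely to fail**

1. Step 5 (proposed new method). What may go wrong: the enolate is protonated before it closes (open-chain Giese product), the crowded aldolate reverts, or ring closure occurs with the C4 methyl rather than the ester in the axial position. Fallback by known reactions, setting out from 3 and coming back at 13. Enolate 7 is made as in step 3 and trapped with allyl bromide to give (2R,3R)-4,4-dimethoxy-2-methyl-3-[2-(2-methyl-1,3-dioxolan-2-yl)ethyl]-2-(prop-2-en-1-yl)cyclohexan-1-one F1. Ozonolysis (O3; Me2S) gives 2-[(1R,2R)-3,3-dimethoxy-1-methyl-2-[2-(2-methyl-1,3-dioxolan-2-yl)ethyl]-6-oxocyclohexyl]acetaldehyde F2. Indium-mediated Barbier allylation of the aldehyde with methyl 2-(bromomethyl)prop-2-enoate (THF/H2O) forms the C2–C3 bond and gives methyl 5-[(1R,2R)-3,3-dimethoxy-1-methyl-2-[2-(2-methyl-1,3-dioxolan-2-yl)ethyl]-6-oxocyclohexyl]-4-hydroxy-2-methylidenepentanoate F3 as a mixture at the carbinol carbon. Dess–Martin oxidation gives methyl 5-[(1R,2R)-3,3-dimethoxy-1-methyl-2-[2-(2-methyl-1,3-dioxolan-2-yl)ethyl]-6-oxocyclohexyl]-2-methylidene-4-oxopentanoate F4. Reductive aldol cyclisation with [(Ph3P)CuH]6 in toluene delivers hydride to the CH2 terminus (which becomes C18) and the copper enolate to C5, giving 13.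

2. Step 3. What may go wrong: slow conjugate addition at the β-carbon flanked by the ketal and the 2-methyl group, competing 1,2-addition, or poor enantiofacial control. Fallback by known reactions, setting out from 4 and coming back at 8. Grignard reagent 6 is treated with ZnCl2 to give bis[2-(2-methyl-1,3-dioxolan-2-yl)ethyl]zinc F5. Copper/phosphoramidite-catalysed conjugate addition of this reagent to bought 4,4-dimethoxycyclohexa-2,5-dien-1-one (an unhindered, symmetric acceptor) gives (5R)-4,4-dimethoxy-5-[2-(2-methyl-1,3-dioxolan-2-yl)ethyl]cyclohex-2-en-1-one F6. Kinetic α′-methylation (lithium diisopropylamide, iodomethane) gives (5R)-4,4-dimethoxy-6-methyl-5-[2-(2-methyl-1,3-dioxolan-2-yl)ethyl]cyclohex-2-en-1-one F7. Hydrogenation (H2, Pd/C) gives (3R)-4,4-dimethoxy-2-methyl-3-[2-(2-methyl-1,3-dioxolan-2-yl)ethyl]cyclohexan-1-one F8. Thermodynamic silylation (Me3SiCl, Et3N, DMF, heat) gives {[(3R)-4,4-dimethoxy-2-methyl-3-[2-(2-methyl-1,3-dioxolan-2-yl)ethyl]cyclohex-1-en-1-yl]oxy}trimethylsilane F9. MeLi followed by 5 alkylates the regiodefined lithium enolate anti to the C9 chain and gives 8.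

3. Step 7. What may go wrong: slow hydrogen-atom transfer to the alkene between two quaternary carbons, or delivery of the second hydrogen to the β face (cis-decalin). Fallback by known reactions, setting out from 14 and coming back at 18; it sets C5 by equilibration instead. Li/NH3 reduction of 14 (the isolated alkene is inert) gives methyl 13,13-ethylenedioxy-2α-hydroxy-8,8-dimethoxy-14,15,17-trinorlabd-5-en-19-oate F10. Silylation gives methyl 2α-(tert-butyldimethylsilyloxy)-13,13-ethylenedioxy-8,8-dimethoxy-14,15,17-trinorlabd-5-en-19-oate F11. Selective ketal hydrolysis as in step 10 gives the β,γ-unsaturated ketone methyl 2α-(tert-butyldimethylsilyloxy)-13,13-ethylenedioxy-8-oxo-14,15,17-trinorlabd-5-en-19-oate F12. DBU moves the alkene into conjugation and equilibrates C5 to the trans ring fusion, giving methyl 2α-(tert-butyldimethylsilyloxy)-13,13-ethylenedioxy-8-oxo-14,15,17-trinorlabd-6-en-19-oate F13 (5α-H). Hydrogenation of the unhindered enone alkene (H2, Pd/C) gives 18.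

**Further compounds**
F1 | step 5 | (2R,3R)-4,4-dimethoxy-2-methyl-3-[2-(2-methyl-1,3-dioxolan-2-yl)ethyl]-2-(prop-2-en-1-yl)cyclohexan-1-one | COC1(OC)CCC(=O)[C@](C)(CC=C)[C@H]1CCC1(C)OCCO1
F2 | step 5 | 2-[(1R,2R)-3,3-dimethoxy-1-methyl-2-[2-(2-methyl-1,3-dioxolan-2-yl)ethyl]-6-oxocyclohexyl]acetaldehyde | COC1(OC)CCC(=O)[C@](C)(CC=O)[C@H]1CCC1(C)OCCO1
F3 | step 5 | methyl 5-[(1R,2R)-3,3-dimethoxy-1-methyl-2-[2-(2-methyl-1,3-dioxolan-2-yl)ethyl]-6-oxocyclohexyl]-4-hydroxy-2-methylidenepentanoate (carbinol epimers) | COC1(OC)CCC(=O)[C@](C)(CC(O)CC(=C)C(=O)OC)[C@H]1CCC1(C)OCCO1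
F4 | step 5 | methyl 5-[(1R,2R)-3,3-dimethoxy-1-methyl-2-[2-(2-methyl-1,3-dioxolan-2-yl)ethyl]-6-oxocyclohexyl]-2-methylidene-4-oxopentanoate | COC1(OC)CCC(=O)[C@](C)(CC(=O)CC(=C)C(=O)OC)[C@H]1CCC1(C)OCCO1
F5 | step 3 | bis[2-(2-methyl-1,3-dioxolan-2-yl)ethyl]zinc | CC1(CC[Zn]CCC2(C)OCCO2)OCCO1
F6 | step 3 | (5R)-4,4-dimethoxy-5-[2-(2-methyl-1,3-dioxolan-2-yl)ethyl]cyclohex-2-en-1-one | COC1(OC)C=CC(=O)C[C@H]1CCC1(C)OCCO1
F7 | step 3 | (5R)-4,4-dimethoxy-6-methyl-5-[2-(2-methyl-1,3-dioxolan-2-yl)ethyl]cyclohex-2-en-1-one (C6 epimers) | COC1(OC)C=CC(=O)C(C)[C@H]1CCC1(C)OCCO1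
F8 | step 3 | (3R)-4,4-dimethoxy-2-methyl-3-[2-(2-methyl-1,3-dioxolan-2-yl)ethyl]cyclohexan-1-one (C2 epimers) | COC1(OC)CCC(=O)C(C)[C@H]1CCC1(C)OCCO1
F9 | step 3 | {[(3R)-4,4-dimethoxy-2-methyl-3-[2-(2-methyl-1,3-dioxolan-2-yl)ethyl]cyclohex-1-en-1-yl]oxy}trimethylsilane | COC1(OC)CCC(O[Si](C)(C)C)=C(C)[C@H]1CCC1(C)OCCO1
F10 | step 7 | methyl 13,13-ethylenedioxy-2α-hydroxy-8,8-dimethoxy-14,15,17-trinorlabd-5-en-19-oate | COC1(OC)CC=C2[C@@](C)(C(=O)OC)C[C@H](O)C[C@]2(C)[C@H]1CCC1(C)OCCO1
F11 | step 7 | methyl 2α-(tert-butyldimethylsilyloxy)-13,13-ethylenedioxy-8,8-dimethoxy-14,15,17-trinorlabd-5-en-19-oate | COC1(OC)CC=C2[C@@](C)(C(=O)OC)C[C@H](O[Si](C)(C)C(C)(C)C)C[C@]2(C)[C@H]1CCC1(C)OCCO1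
F12 | step 7 | methyl 2α-(tert-butyldimethylsilyloxy)-13,13-ethylenedioxy-8-oxo-14,15,17-trinorlabd-5-en-19-oate | O=C1CC=C2[C@@](C)(C(=O)OC)C[C@H](O[Si](C)(C)C(C)(C)C)C[C@]2(C)[C@H]1CCC1(C)OCCO1
F13 | step 7 | methyl 2α-(tert-butyldimethylsilyloxy)-13,13-ethylenedioxy-8-oxo-14,15,17-trinorlabd-6-en-19-oate (5α-H) | O=C1C=C[C@H]2[C@@](C)(C(=O)OC)C[C@H](O[Si](C)(C)C(C)(C)C)C[C@]2(C)[C@H]1CCC1(C)OCCO1
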